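**Plan**

1. Cuts (target numbered as a 2H-chromene: O1, C2, C3=C4, C4a, C5 ketone, C6 acyl carbon, C7 enol carbon, C8 quaternary carbon, C8a): the side-chain methyl ester; the C8–prenyl bond (asymmetric decarboxylative prenylation of a C8 prenyl ester); the C6–acyl bond; the ring bond C7–C8; the pyran bonds C4–C4a and O1–C2 (prenal annulation); C8–C8a (decarboxylative Claisen); C8–CH2 of the side chain (malonate alkylation).
2. Forward order: side-chain iodide 9 → malonic half ester 13 → keto dioxinone 18 → pyran ring (ring A, step 10) → carbocycle (ring B) by thermal C7–C8 closure of an acylketene (step 11) → C6 acylation → C8 prenylation → ester hydrolysis.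
3. Enabling feature: C7 is a carbonyl-level carbon and C8 is attached to the enol-ether carbon C8a. In precursor 21, ring A holds the masked acylketene arm (future C5–C6–C7) and the acidic C8–H arm cis on its C4a=C8a double bond and locks the C8a oxygen as the ring ether, so C7 and C8 become the termini of a hexatriene (C7=C6–C5=C4a–C8a=C8).
4. Helper: a prenyl ester on C8 acidifies C8–H for the ring closure, keeps ring B non-aromatic so that C6 can be acylated under mild conditions, and is then turned into the C8 prenyl group with loss of CO2.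
5. Stereochemistry: the side-chain centre comes from an (S)-4-benzyloxazolidinone-controlled alkylation (step 2); the butanoyl centre from (2R)-2-methylbutanoic acid; C8 from the chiral palladium catalyst in step 13 (C8 is formed without control in step 11 and erased before it is reset); the E enoate from cross-metathesis.

Key step: step 11

Assumption: the sense of induction of the Trost ligand in step 13 cannot be derived from the substrate alone; the ligand enantiomer is chosen so that (8R) is formed, the sense being checked in the first run.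

**Route**

Step 1
Reactants: 1 (4S)-4-benzyl-1,3-oxazolidin-2-one; 2 3-methylbut-2-enoyl chloride
Product: 3 (4S)-4-benzyl-3-(3-methylbut-2-enoyl)-1,3-oxazolidin-2-one
Conditions: n-BuLi, THF, −78 °C; then 2, −78 to 0 °C
Reagents that add atoms: none
Why: N-acylation of the lithiated oxazolidinone by the acid chloride (imide formation for an Evans alkylation) should proceed cleanly and creates no stereocentre.

Step 2
Reactants: 3 (4S)-4-benzyl-3-(3-methylbut-2-enoyl)-1,3-oxazolidin-2-one; 4 allyl iodide
Product: 5 (4S)-4-benzyl-3-[(2S)-2-(prop-1-en-2-yl)pent-4-enoyl]-1,3-oxazolidin-2-one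
Conditions: NaN(SiMe3)2, THF, −78 °C; then 4, −78 to −45 °C
Reagents that add atoms: none
Why: Evans deconjugative asymmetric alkylation, in which γ-deprotonation gives the chelated Z(O) sodium dienolate that is allylated at the α-carbon on the face opposite the benzyl group, should set the (2S) centre (the later side-chain stereocentre) and leave the isopropenyl group.

Step 3
Reactants: 5 (4S)-4-benzyl-3-[(2S)-2-(prop-1-en-2-yl)pent-4-enoyl]-1,3-oxazolidin-2-one
Product: 6 (2S)-2-(prop-1-en-2-yl)pent-4-en-1-ol
Conditions: LiBH4, Et2O, H2O (1 equiv), 0 °C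
Reagents that add atoms: none
Why: reductive cleavage of the N-acyl oxazolidinone by LiBH4 should give the primary alcohol without touching the α-stereocentre and return the auxiliary.

Step 4
Reactants: 6 (2S)-2-(prop-1-en-2-yl)pent-4-en-1-ol; 7 methyl methacrylate
Product: 8 methyl (2E,5S)-5-(hydroxymethyl)-2,6-dimethylhepta-2,6-dienoate
Conditions: 7 (10 equiv), second-generation Grubbs catalyst RuCl2(=CHPh)(PCy3)(H2IMes) (5 mol %), CH2Cl2, 40 °C
Reagents that add atoms: none
Why: olefin cross-metathesis of the monosubstituted alkene with the methacrylate should give the thermodynamically favoured E trisubstituted enoate, the 1,1-disubstituted isopropenyl group being too hindered to take part.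

Step 5
Reactants: 8 methyl (2E,5S)-5-(hydroxymethyl)-2,6-dimethylhepta-2,6-dienoate
Product: 9 methyl (2E,5S)-5-(iodomethyl)-2,6-dimethylhepta-2,6-dienoate
Conditions: I2, PPh3, imidazole, CH2Cl2, 0 °C to rt
Reagents that add atoms: iodine, II
Why: Appel-type iodination replaces the primary hydroxyl by iodide through SN2 at the CH2 carbon, so the adjacent stereocentre is not involved.

Step 6
Reactants: 10 Meldrum's acid; 11 prenol
Product: 12 prenyl hydrogen malonate
Conditions: toluene, 100 °C
Reagents that add atoms: none
Why: thermal alcoholysis of Meldrum's acid (ring opening with loss of acetone) is a standard entry to malonic half esters.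

Step 7
Reactants: 12 prenyl hydrogen malonate; 9 methyl (2E,5S)-5-(iodomethyl)-2,6-dimethylhepta-2,6-dienoate
Product: 13 methyl (2E,5R)-5-{2-carboxy-3-[(3-methylbut-2-en-1-yl)oxy]-3-oxopropyl}-2,6-dimethylhepta-2,6-dienoate
Conditions: LiN(iPr)2 (2.1 equiv), THF, −78 to 0 °C; then 9, DMPU, 0 °C to rt; dilute HCl work-up
Reagents that add atoms: none
Why: C-alkylation of the malonic half-ester dianion (carboxylate ester enolate) by SN2 on the primary iodide should join the side chain, the new malonate centre being configurationally irrelevant and the descriptor at C5 changing only by priority.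

Step 8
Reactants: 14 2,2,6-trimethyl-4H-1,3-dioxin-4-one
Product: 15 (2,2-dimethyl-4-oxo-4H-1,3-dioxin-6-yl)acetic acid
Conditions: LiN(iPr)2, THF, −78 °C; CO2 (gas), −78 °C to rt; dilute HCl work-up
Reagents that add atoms: carbon dioxide, O=C=O
Why: kinetic γ-deprotonation gives the lithium dienolate of the dioxinone, which should be carboxylated at the exocyclic carbon as it is acylated there by other acyl electrophiles.

Step 9
Reactants: 15 (2,2-dimethyl-4-oxo-4H-1,3-dioxin-6-yl)acetic acid; 13 malonic half ester
Product: 18 keto dioxinone prenyl ester, via imidazolide 16 (not isolated), via acylmalonic acid 17 (not isolated)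
Conditions: 15, CDI, THF, rt; then 13, MgCl2, Et3N, MeCN, rt to 40 °C; aqueous citric acid work-up
Reagents that add atoms: none
Why: Masamune-Brooks decarboxylative Claisen condensation, in which the magnesium enolate of the half ester is C-acylated by the acyl imidazolide and the acylmalonic acid loses CO2, should give the β-keto ester with the ketone (future C8a) placed between the future C8 and C4a.

Step 10
Reactants: 18 keto dioxinone prenyl ester; 19 prenal
Product: 21 pyranyl dioxinone, via dienone 20 (not isolated)
Conditions: 19 (1.5 equiv), ethylenediammonium diacetate (20 mol %), CH2Cl2, rt to 40 °C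
Reagents that add atoms: none
Why: Knoevenagel condensation at the only CH2 flanked by the ketone and the dioxinone, followed by oxa-6π electrocyclization of the 1-oxatriene (formal [3+3] pyran annulation), should build ring A with defined regiochemistry, because the dioxinone carbon has no carbonyl oxygen and only the ketone oxygen can close.

Step 11
Reactants: 21 pyranyl dioxinone
Product: 24 prenyl 7-hydroxy-5-oxo-5,8-dihydro-2H-chromene-8-carboxylate, via acylketene 22 (not isolated), via dienylketene 23 (not isolated)
Conditions: toluene (0.01 M), 110 °C, argon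
Reagents that add atoms: none
Why: Proposed new method: retro-[4+2] loss of acetone from the dioxinone unveils acylketene 22 (C7 is the ketene carbon), whose malonate-type C8–H, acidified by the ester and by conjugation through C8a=C4a to the C5 ketone, shifts to the C5 oxygen to give dienylketene 23, which closes by thermal disrotatory 6π electrocyclization (C7–C8 bond) to the cyclohexa-2,4-dienone, isolated as its enol 24. The closest known reaction types are the 6π ring closure of dienylketenes to cyclohexa-2,4-dienones (the last event of cyclobutenone-based benzannulations) and the C-acylation of 1,3-dicarbonyl C–H bonds by dioxinone-derived acylketenes. Ring B is closed in a 6-(enolendo) sense at the digonal ketene carbon, equivalent to a hexatriene to cyclohexadiene electrocyclization. The new quaternary centre C8 is formed without control and needs none, because it is erased and reset in step 13. The step needs C- over O-acylation and ring closure over ketene dimerization: the C8a oxygen is locked in the pyran ether so no enol oxygen can reach the ketene, the two arms are held cis on the ring A double bond, and high dilution suppresses intermolecular capture.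

Step 12
Reactants: 24 prenyl 7-hydroxy-5-oxo-5,8-dihydro-2H-chromene-8-carboxylate; 25 (2R)-2-methylbutanoic acid
Product: 27 C6-acylated triketone prenyl ester, via enol ester 26 (not isolated)
Conditions: 25, DCC, DMAP (0.3 equiv), CH2Cl2, 0 °C to rt
Reagents that add atoms: none
Why: carbodiimide and DMAP C-acylation of a cyclic 1,3-dione, in which O-acylation to the enol ester is followed by DMAP-mediated O to C acyl migration, should place the acyl group on C6, the (R) α-centre coming unchanged from the acid.

Step 13
Reactants: 27 C6-acylated triketone prenyl ester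
Product: 28 methyl (2E,5R)-5-{[(8R)-7-hydroxy-2,2-dimethyl-6-[(2R)-2-methylbutanoyl]-8-(3-methylbut-2-en-1-yl)-5-oxo-5,8-dihydro-2H-chromen-8-yl]methyl}-2,6-dimethylhepta-2,6-dienoate
Conditions: Pd2(dba)3 (2.5 mol %), DACH-phenyl Trost ligand (6 mol %, the enantiomer that gives 8R), degassed THF, rt
Reagents that add atoms: none
Why: stereoablative decarboxylative asymmetric allylic alkylation (Tsuji-Trost type), in which zerovalent palladium ionizes the prenyl ester, the β-keto carboxylate loses CO2 to give the planar phloroglucinolate (erasing C8) and the chiral ligand directs attack of C8 on the CH2 terminus of the 1,1-dimethylallyl palladium cation to one face, should set (8R) and the linear prenyl group.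

Step 14
Reactants: 28 methyl ester of the target
Product: 29 target acid
Conditions: LiOH, THF/MeOH/H2O, rt to 40 °C, argon; dilute HCl work-up
Reagents that add atoms: lithium hydroxide, [Li+].[OH-]
Why: saponification of the methyl enoate should free the acid, the β-triketone being protected as its enolate under the basic conditions so that neither the ring nor the acyl α-centre is attacked.

**Compound list**

1 | (4S)-4-benzyl-1,3-oxazolidin-2-one | O=C1N[C@@H](Cc2ccccc2)CO1 | starting material
2 | 3-methylbut-2-enoyl chloride | CC(C)=CC(=O)Cl | starting material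
3 | (4S)-4-benzyl-3-(3-methylbut-2-enoyl)-1,3-oxazolidin-2-one | CC(C)=CC(=O)N1[C@@H](Cc2ccccc2)COC1=O | intermediate
4 | allyl iodide (3-iodoprop-1-ene) | C=CCI | starting material
5 | (4S)-4-benzyl-3-[(2S)-2-(prop-1-en-2-yl)pent-4-enoyl]-1,3-oxazolidin-2-one | C=C(C)[C@H](CC=C)C(=O)N1[C@@H](Cc2ccccc2)COC1=O | intermediate
6 | (2S)-2-(prop-1-en-2-yl)pent-4-en-1-ol | C=C(C)[C@H](CC=C)CO | intermediate
7 | methyl methacrylate | C=C(C)C(=O)OC | starting material
8 | methyl (2E,5S)-5-(hydroxymethyl)-2,6-dimethylhepta-2,6-dienoate | C=C(C)[C@H](C/C=C(\C)C(=O)OC)CO | intermediate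
9 | methyl (2E,5S)-5-(iodomethyl)-2,6-dimethylhepta-2,6-dienoate | C=C(C)[C@H](C/C=C(\C)C(=O)OC)CI | intermediate
10 | Meldrum's acid (2,2-dimethyl-1,3-dioxane-4,6-dione) | CC1(C)OC(=O)CC(=O)O1 | starting material
11 | prenol (3-methylbut-2-en-1-ol) | CC(C)=CCO | starting material
12 | prenyl hydrogen malonate (3-[(3-methylbut-2-en-1-yl)oxy]-3-oxopropanoic acid) | CC(C)=CCOC(=O)CC(=O)O | intermediate
13 | methyl (2E,5R)-5-{2-carboxy-3-[(3-methylbut-2-en-1-yl)oxy]-3-oxopropyl}-2,6-dimethylhepta-2,6-dienoate (both epimers at the malonate carbon) | C=C(C)[C@H](C/C=C(\C)C(=O)OC)CC(C(=O)O)C(=O)OCC=C(C)C | intermediate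
14 | 2,2,6-trimethyl-4H-1,3-dioxin-4-one | CC1=CC(=O)OC(C)(C)O1 | starting material
15 | (2,2-dimethyl-4-oxo-4H-1,3-dioxin-6-yl)acetic acid | OC(=O)CC1=CC(=O)OC(C)(C)O1 | intermediate
16 | 6-[2-(1H-imidazol-1-yl)-2-oxoethyl]-2,2-dimethyl-4H-1,3-dioxin-4-one (acyl imidazolide) | O=C(CC1=CC(=O)OC(C)(C)O1)n1ccnc1 | intermediate
17 | acylmalonic acid: 13 carrying the (2,2-dimethyl-4-oxo-4H-1,3-dioxin-6-yl)acetyl group on the malonate carbon | C=C(C)[C@H](C/C=C(\C)C(=O)OC)CC(C(=O)O)(C(=O)OCC=C(C)C)C(=O)CC1=CC(=O)OC(C)(C)O1 | intermediate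
18 | 3-methylbut-2-en-1-yl 4-(2,2-dimethyl-4-oxo-4H-1,3-dioxin-6-yl)-2-[(2R,4E)-6-methoxy-5-methyl-6-oxo-2-(prop-1-en-2-yl)hex-4-en-1-yl]-3-oxobutanoate (both epimers at C2) | C=C(C)[C@H](C/C=C(\C)C(=O)OC)CC(C(=O)OCC=C(C)C)C(=O)CC1=CC(=O)OC(C)(C)O1 | intermediate
19 | prenal (3-methylbut-2-enal) | CC(C)=CC=O | starting material
20 | Knoevenagel dienone: 18 carrying a 3-methylbut-2-en-1-ylidene group on C4 of the butanoate | C=C(C)[C@H](C/C=C(\C)C(=O)OC)CC(C(=O)OCC=C(C)C)C(=O)C(=CC=C(C)C)C1=CC(=O)OC(C)(C)O1 | intermediate
21 | 1-(3-methylbut-2-en-1-yl) 8-methyl (4R,6E)-2-[5-(2,2-dimethyl-4-oxo-4H-1,3-dioxin-6-yl)-2,2-dimethyl-2H-pyran-6-yl]-7-methyl-4-(prop-1-en-2-yl)oct-6-enedioate (both epimers at C2) | C=C(C)[C@H](C/C=C(\C)C(=O)OC)CC(C(=O)OCC=C(C)C)C1=C(C2=CC(=O)OC(C)(C)O2)C=CC(C)(C)O1 | intermediate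
22 | acylketene: 21 with the dioxinone replaced by a 3-oxoprop-2-enoyl (C(=O)CH=C=O) group on pyran C5 | C=C(C)[C@H](C/C=C(\C)C(=O)OC)CC(C(=O)OCC=C(C)C)C1=C(C(=O)C=C=O)C=CC(C)(C)O1 | intermediate
23 | dienylketene: tautomer of 22 with the C5 enol and the exocyclic C8=C8a double bond | C=C(C)[C@H](C/C=C(\C)C(=O)OC)CC(C(=O)OCC=C(C)C)=C1OC(C)(C)C=CC1=C(O)C=C=O | intermediate
24 | 3-methylbut-2-en-1-yl 7-hydroxy-8-[(2R,4E)-6-methoxy-5-methyl-6-oxo-2-(prop-1-en-2-yl)hex-4-en-1-yl]-2,2-dimethyl-5-oxo-5,8-dihydro-2H-chromene-8-carboxylate (both epimers at C8) | C=C(C)[C@H](C/C=C(\C)C(=O)OC)CC1(C(=O)OCC=C(C)C)C(O)=CC(=O)C2=C1OC(C)(C)C=C2 | intermediate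
25 | (2R)-2-methylbutanoic acid | CC[C@@H](C)C(=O)O | starting material
26 | enol ester: 5-O-[(2R)-2-methylbutanoyl] derivative of 24 (7-oxo tautomer) | C=C(C)[C@H](C/C=C(\C)C(=O)OC)CC1(C(=O)OCC=C(C)C)C(=O)C=C(OC(=O)[C@H](C)CC)C2=C1OC(C)(C)C=C2 | intermediate
27 | 3-methylbut-2-en-1-yl 7-hydroxy-8-[(2R,4E)-6-methoxy-5-methyl-6-oxo-2-(prop-1-en-2-yl)hex-4-en-1-yl]-2,2-dimethyl-6-[(2R)-2-methylbutanoyl]-5-oxo-5,8-dihydro-2H-chromene-8-carboxylate (both epimers at C8) | C=C(C)[C@H](C/C=C(\C)C(=O)OC)CC1(C(=O)OCC=C(C)C)C(O)=C(C(=O)[C@H](C)CC)C(=O)C2=C1OC(C)(C)C=C2 | intermediate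
28 | methyl (2E,5R)-5-{[(8R)-7-hydroxy-2,2-dimethyl-6-[(2R)-2-methylbutanoyl]-8-(3-methylbut-2-en-1-yl)-5-oxo-5,8-dihydro-2H-chromen-8-yl]methyl}-2,6-dimethylhepta-2,6-dienoate | C=C(C)[C@H](C/C=C(\C)C(=O)OC)C[C@]1(CC=C(C)C)C(O)=C(C(=O)[C@H](C)CC)C(=O)C2=C1OC(C)(C)C=C2 | intermediate
29 | (2E,5R)-5-{[(8R)-7-hydroxy-2,2-dimethyl-6-[(2R)-2-methylbutanoyl]-8-(3-methylbut-2-en-1-yl)-5-oxo-5,8-dihydro-2H-chromen-8-yl]methyl}-2,6-dimethylhepta-2,6-dienoic acid | C=C(C)[C@H](C/C=C(\C)C(=O)O)C[C@]1(CC=C(C)C)C(O)=C(C(=O)[C@H](C)CC)C(=O)C2=C1OC(C)(C)C=C2 | target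

**Count**

Total steps: 14. Longest linear sequence: 12 steps (1–5, 7, 9–14); steps 6 and 8 are side branches.

**Steps most likely to fail**

Step 11 (Proposed new method). The acylketene may be consumed by dimerization or by other intermolecular capture before the C8–H shift and ring closure take place, or the pyran may open thermally and divert the ketene. Fallback with known chemistry: 21 is heated in toluene with methanol (10 equiv, 110 °C), which should intercept the acylketene as the methyl β-keto ester F1. F1 is then treated with DBU (2 equiv, MeCN, 50 °C), so that the malonate-type carbanion at the future C8 attacks the methyl ester in a Dieckmann (intramolecular Claisen) condensation, driven by the acidity of the product, and the route is rejoined at 24.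

Step 13. The catalyst may give poor facial selectivity at C8, attack at the substituted allyl terminus (reverse prenyl), or O-prenylation that does not funnel to carbon. Fallback: from 27 the ester is removed without transfer of the prenyl group, using Pd(PPh3)4 (5 mol %) and morpholine as scavenger in THF, which should give after loss of CO2 the aromatic acylphloroglucinol chromene F2. F2 is then dearomatized by C8 alkylation with prenyl bromide under chiral phase-transfer conditions (N-(9-anthracenylmethyl)cinchoninium or -cinchonidinium bromide, the pseudoenantiomer being chosen for the required face; CsOH, toluene, −40 °C), the known alkylative dearomatization of acylphloroglucinols, and the route is rejoined at 28.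

Step 9. The imidazolide 16 may self-condense through its acidic CH2 group, or C-acylation of the hindered substituted magnesium malonate may be too slow. Fallback that reverses the order of bond formation: 16 is condensed with the magnesium salt of the unsubstituted half ester 12 (MgCl2, Et3N, MeCN), which should give, through the acylmalonic acid F3 and loss of CO2, the unsubstituted keto ester F4. F4 is then alkylated at the β-keto ester carbon with iodide 9 (K2CO3, acetone, 50 °C), and the route is rejoined at 18.

**Further compounds**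

F1 | step 11 | 1-(3-methylbut-2-en-1-yl) 8-methyl (4R,6E)-2-[5-(3-methoxy-3-oxopropanoyl)-2,2-dimethyl-2H-pyran-6-yl]-7-methyl-4-(prop-1-en-2-yl)oct-6-enedioate | C=C(C)[C@H](C/C=C(\C)C(=O)OC)CC(C(=O)OCC=C(C)C)C1=C(C(=O)CC(=O)OC)C=CC(C)(C)O1
F2 | step 13 | methyl (2E,5R)-5-{[5,7-dihydroxy-2,2-dimethyl-6-[(2R)-2-methylbutanoyl]-2H-chromen-8-yl]methyl}-2,6-dimethylhepta-2,6-dienoate | C=C(C)[C@H](C/C=C(\C)C(=O)OC)Cc1c(O)c(C(=O)[C@H](C)CC)c(O)c2c1OC(C)(C)C=C2
F3 | step 9 | 2-[(2,2-dimethyl-4-oxo-4H-1,3-dioxin-6-yl)acetyl]-3-[(3-methylbut-2-en-1-yl)oxy]-3-oxopropanoic acid | CC(C)=CCOC(=O)C(C(=O)O)C(=O)CC1=CC(=O)OC(C)(C)O1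
F4 | step 9 | 3-methylbut-2-en-1-yl 4-(2,2-dimethyl-4-oxo-4H-1,3-dioxin-6-yl)-3-oxobutanoate | CC(C)=CCOC(=O)CC(=O)CC1=CC(=O)OC(C)(C)O1
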